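The cyclohexene core (ring carbons C1–C6) holds C7 on C1 and the oxygen on C4 on the same face, on either side of the C5=C6 bond. That cis-1,4 pair is treated as a severed C7(=O)–O–C4 lactone bridge, so the ring is disconnected to a 2-oxabicyclo[2.2.2]octenone made by one amine-catalysed asymmetric [4+2] addition of 3-hydroxy-2-pyrone to an (E)-β-silyl enone. This operation forms C1–C2 and C3–C4, closes the carbocycle and sets all four stereocentres; acetyl (C2) and silicon (C3) are then exchanged for oxygen with retention. The precursors are the planar pyrone and (E)-4-[dimethyl(phenyl)silyl]but-3-en-2-one.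

Key step: step 3

Numbering: target numbering is used throughout. C1 is the carbinol carbon bearing C7, C2 and C3 are the diol carbons, C4 carries the ring benzoate, and C5=C6 is the alkene. β is the ring face of the C1 hydroxyl and α the face of C7. In this numbering the target is (1S,2S,3S,4R), with 1β-OH, 2β-OH, 3α-OH and 4α-OBz.

Assumption: the pseudoenantiomer of the cinchona catalyst that gives the enantiomer drawn would be fixed in a first screen, and the route is written for it.

Remark: the dienophile is approached through the propargylic alcohol, because direct platinum-catalysed hydrosilylation of the ynone risks the α-silyl regioisomer and reduction of the carbonyl group.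

Step 1
Reactants: 1 but-3-yn-2-ol (racemic); 2 dimethyl(phenyl)silane
Product: 3 (E)-4-[dimethyl(phenyl)silyl]but-3-en-2-ol (racemic)
Conditions: PtCl2 (cat.), XPhos (cat.), THF, 50 °C
Reagents that add atoms: none
Why: Platinum-catalysed alkyne hydrosilylation (syn addition of Si–H) of a terminal propargylic alcohol with a bulky biarylphosphine should deliver silicon to the terminal carbon and give the E vinylsilane only; the racemic carbinol centre is erased in step 2.

Step 2
Reactants: 3 (E)-4-[dimethyl(phenyl)silyl]but-3-en-2-ol
Product: 4 (E)-4-[dimethyl(phenyl)silyl]but-3-en-2-one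
Conditions: MnO2, CH2Cl2, rt
Reagents that add atoms: none
Why: Activated MnO2 oxidises allylic alcohols to enones under neutral conditions (allylic alcohol oxidation) and should leave the vinylsilane and its E geometry untouched.

Step 3
Reactants: 4 (E)-4-[dimethyl(phenyl)silyl]but-3-en-2-one; 5 3-hydroxy-2H-pyran-2-one
Product: 6 bicyclic lactone 8-acetyl-4-hydroxy-7-[dimethyl(phenyl)silyl]-2-oxabicyclo[2.2.2]oct-5-en-3-one (route numbering: C7(=O)–O bridge from C1 to C4; C1–OH; acetyl on C2 endo; silicon on C3 exo)
Conditions: 1-[3,5-bis(trifluoromethyl)phenyl]-3-(9-deoxy-epi-quinidin-9-yl or 9-deoxy-epi-quinin-9-yl)thiourea (10 mol %; whichever pseudoenantiomer leads to 6), Et2O, 0 °C → rt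
Reagents that add atoms: none
Why: The quinuclidine nitrogen deprotonates the 3-OH of 5, and the chiral ammonium olate, held as an ion pair while the thiourea N–H bonds grip the enone carbonyl of 4, adds through an asynchronous [4+2] transition state in which pyrone C6 bonds to the silyl-bearing β-carbon (C3–C4) slightly ahead of pyrone C3 bonding to the α-carbon (C1–C2). The closest known reaction type is the cinchona-amine-catalysed asymmetric Diels–Alder reaction of 3-hydroxy-2-pyrones with β-substituted enones, applied here to a β-silyl enone, a kind of acceptor that already takes part in amine-catalysed conjugate additions. The one new ring, the carbocycle C1–C6, closes by intermolecular suprafacial cycloaddition through a boat transition state (in stepwise terms a Michael addition followed by a 6-(enolexo)-exo-trig aldol), and the former pyrone lactone is left as the C7(=O)–O–C4 bridge. C1 and C4 are set together by the pyrone face that the catalyst leaves open (their cis relation is enforced by the bridge), C2 by placement of the acetyl group endo, under the diene and syn to C5=C6, and C3 by the E geometry of 4, which puts silicon trans to acetyl and syn to the lactone bridge. The step needs regio-, endo- and enantiofacial selectivity: the first follows from the olate of 5, whose donor character is greatest at C6, the second from the carbonyl-endo preference reinforced by the bulky silyl group seeking the exo side, and the third from the catalyst.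

Step 4
Reactants: 6 bicyclic acetyl lactone
Product: 7 4-hydroxy-3-oxo-7-[dimethyl(phenyl)silyl]-2-oxabicyclo[2.2.2]oct-5-en-8-yl acetate (C2–OAc endo; other centres as in 6)
Conditions: mCPBA, CH2Cl2, rt
Reagents that add atoms: mCPBA (3-chloroperoxybenzoic acid), OOC(=O)c1cccc(Cl)c1
Why: Baeyer–Villiger oxidation in which the secondary C2 migrates in preference to methyl with retention of configuration, while the C5=C6 bond, deactivated by the allylic lactone oxygen at C4 and the acylated carbinol at C1, should be epoxidised much more slowly than the ketone, which is activated by a hydrogen bond from C1–OH.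

Step 5
Reactants: 7 bicyclic silyl acetate
Product: 9 4,7-dihydroxy-3-oxo-2-oxabicyclo[2.2.2]oct-5-en-8-yl acetate (C3–OH exo; C2–OAc endo), via fluorodimethylsilyl lactone 8 (not isolated)
Conditions: BF3·2AcOH, CH2Cl2, rt; then mCPBA, KF, DMF, rt
Reagents that add atoms: mCPBA (3-chloroperoxybenzoic acid), OOC(=O)c1cccc(Cl)c1
Why: Fleming–Tamao oxidation: ipso-protodesilylation removes phenyl as benzene to leave the fluorosilane, whose peracid adduct rearranges with migration of C3 from silicon to oxygen with retention, and in the rigid bicycle the C3–Si bond is antiperiplanar to neither the C2–OAc nor the C4–O bond, so β-elimination is blocked.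

Step 6
Reactants: 9 bicyclic hydroxy acetate
Product: 10 methyl 1β,2β,3α,4α-tetrahydroxycyclohex-5-ene-1α-carboxylate
Conditions: K2CO3 (cat.), MeOH, 0 °C → rt; then Amberlite IR-120 (H+)
Reagents that add atoms: methanol, CO
Why: Methoxide-catalysed transesterification opens the strained bridging lactone to the methyl ester and the C4 hydroxyl and strips the acetate as methyl acetate, and no stereocentre carries an acidic hydrogen, so none can epimerise.

Step 7
Reactants: 10 tetraol methyl ester
Product: 11 2,3-O-butane-2,3-diacetal of 10 (trans-fused 2,3-dimethoxy-2,3-dimethyl-1,4-dioxane; both acetal carbons S, methoxy groups axial)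
Conditions: 2,2,3,3-tetramethoxybutane, CSA (cat.), HC(OMe)3, MeOH, reflux
Reagents that add atoms: 2,2,3,3-tetramethoxybutane, COC(C)(OC)C(C)(OC)OC
Why: Thermodynamically controlled butane-2,3-diacetal formation selects the only trans-vicinal diol, C2/C3, because only there can a trans-fused chair dioxane hold both methoxy groups axial (double anomeric stabilisation), which also fixes the two new acetal centres.

Step 8
Reactants: 11 diacetal methyl ester
Product: 12 diacetal triol with C7H2OH on C1 (free 1β-OH and 4α-OH)
Conditions: LiAlH4, THF, 0 °C
Reagents that add atoms: none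
Why: Hydride reduction of the α-hydroxy methyl ester gives the primary alcohol at C7, and the acetal, the alkene and all stereocentres are inert to LiAlH4 at this temperature.

Step 9
Reactants: 12 diacetal triol
Product: 13 diacetal 7-O,4-O-dibenzoate (tertiary 1β-OH free)
Conditions: BzCl, pyridine, DMAP (cat.), CH2Cl2, 0 °C → rt
Reagents that add atoms: benzoyl chloride, O=C(Cl)c1ccccc1
Why: DMAP-catalysed acylation esterifies the primary C7–OH and the secondary allylic C4–OH, while the tertiary C1–OH is too hindered to react under these conditions.

Step 10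
Reactants: 13 diacetal dibenzoate
Product: 14 target, [(1S,4R,5S,6S)-4-(benzoyloxy)-1,5,6-trihydroxycyclohex-2-en-1-yl]methyl benzoate (route numbering 1S,2S,3S,4R)
Conditions: TFA/H2O (9:1), 0 °C → rt
Reagents that add atoms: none
Why: Acid-catalysed acetal hydrolysis releases the C2/C3 diol as butane-2,3-dione and methanol leave, and the two benzoates and the tertiary alcohol should survive the brief exposure with no stereocentre touched.

Compound list
1 | but-3-yn-2-ol (racemic) | CC(O)C#C | starting material
2 | dimethyl(phenyl)silane | C[SiH](C)c1ccccc1 | starting material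
3 | (E)-4-[dimethyl(phenyl)silyl]but-3-en-2-ol (racemic) | CC(O)/C=C/[Si](C)(C)c1ccccc1 | intermediate
4 | (E)-4-[dimethyl(phenyl)silyl]but-3-en-2-one | CC(=O)/C=C/[Si](C)(C)c1ccccc1 | intermediate
5 | 3-hydroxy-2H-pyran-2-one | O=c1occcc1O | starting material
6 | 8-acetyl-4-hydroxy-7-[dimethyl(phenyl)silyl]-2-oxabicyclo[2.2.2]oct-5-en-3-one (acetyl endo, silyl exo) | O=C2[C@@]1(O)C=C[C@@H](O2)[C@@H]([Si](C)(C)c3ccccc3)[C@@H]1C(C)=O | intermediate
7 | 4-hydroxy-3-oxo-7-[dimethyl(phenyl)silyl]-2-oxabicyclo[2.2.2]oct-5-en-8-yl acetate (acetate endo, silyl exo) | O=C2[C@@]1(O)C=C[C@@H](O2)[C@@H]([Si](C)(C)c3ccccc3)[C@@H]1OC(C)=O | intermediate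
8 | 7-[fluoro(dimethyl)silyl]-4-hydroxy-3-oxo-2-oxabicyclo[2.2.2]oct-5-en-8-yl acetate (not isolated) | O=C2[C@@]1(O)C=C[C@@H](O2)[C@@H]([Si](C)(C)F)[C@@H]1OC(C)=O | intermediate
9 | 4,7-dihydroxy-3-oxo-2-oxabicyclo[2.2.2]oct-5-en-8-yl acetate (7-OH exo, acetate endo) | O=C2[C@@]1(O)C=C[C@@H](O2)[C@@H](O)[C@@H]1OC(C)=O | intermediate
10 | methyl 1β,2β,3α,4α-tetrahydroxycyclohex-5-ene-1α-carboxylate (route numbering) | COC(=O)[C@@]1(O)C=C[C@@H](O)[C@@H](O)[C@@H]1O | intermediate
11 | 2,3-O-butane-2,3-diacetal of 10 (acetal carbons S,S) | COC(=O)[C@@]1(O)C=C[C@@H](O)[C@H]2O[C@](C)(OC)[C@@](C)(OC)O[C@H]12 | intermediate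
12 | diacetal triol (C7H2OH, 1β-OH, 4α-OH) | OC[C@@]1(O)C=C[C@@H](O)[C@H]2O[C@](C)(OC)[C@@](C)(OC)O[C@H]12 | intermediate
13 | diacetal 7-O,4-O-dibenzoate | O=C(OC[C@@]1(O)C=C[C@@H](OC(=O)c3ccccc3)[C@H]2O[C@](C)(OC)[C@@](C)(OC)O[C@H]12)c4ccccc4 | intermediate
14 | [(1S,4R,5S,6S)-4-(benzoyloxy)-1,5,6-trihydroxycyclohex-2-en-1-yl]methyl benzoate | O=C(OC[C@@]1(O)C=C[C@@H](OC(=O)c2ccccc2)[C@@H](O)[C@@H]1O)c1ccccc1 | target

Total step count: 10. Longest linear sequence: 10 steps (1 → 14); pyrone 5 enters at step 3.

Steps most likely to fail

Step 3. The catalyst may discriminate poorly between the two pyrone faces or between acetyl-endo and acetyl-exo approach, or the bulky silyl group may slow the addition within the catalyst pocket. Fallback, from 4 and 5: the cycloaddition would be run with NEt3 (cat.) in CH2Cl2, relying only on the regiochemistry and endo preference inherent to the olate. This should give 6 as a racemate together with the mirror-image adduct F1. The two would be separated by preparative chromatography on a chiral stationary phase (supercritical CO2/MeOH), returning to the route at 6.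

Step 4. The electrophilic peracid may epoxidise C5=C6 in competition with a slow ketone oxidation, or the free β-hydroxy ketone may be lost by retro-aldol cleavage. Fallback, from 6: the C1 hydroxyl would be capped (TMSCl, imidazole, DMF) to give the C1-O-trimethylsilyl ether of 6 F2. A Lewis-acid-activated silyl peroxide, (Me3SiO)2 with SnCl4 and trans-cyclohexane-1,2-diamine in CH2Cl2 over 4 Å sieves, effects Baeyer–Villiger oxidation without transferring oxygen to alkenes and should give the C1-O-trimethylsilyl ether of 7 F3. Dilute HCl in THF would then remove the silyl ether, returning at 7.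

Step 5. The strong acid of the protodesilylation may ionise the allylic C4–O bond or trigger β-elimination of silicon, or the peracid may attack the alkene during the C–Si oxidation. Fallback, from 1: the silicon group would be made fluoride-labile from the outset. Hydrosilylation of 1 with benzyl(dimethyl)silane under the step 1 conditions would give (E)-4-[benzyl(dimethyl)silyl]but-3-en-2-ol F4, and MnO2 would give (E)-4-[benzyl(dimethyl)silyl]but-3-en-2-one F5. The cycloaddition of step 3 with 5 would give the benzyl(dimethyl)silyl analogue of 6 F6, and mCPBA the benzyl(dimethyl)silyl analogue of 7 F7. Bu4NF in THF at 0 °C would cleave the benzyl–silicon bond to fluorosilane 8, which would be oxidised in the same flask with H2O2/KHCO3 in MeOH (Tamao oxidation), with no strong acid and no peracid, returning at 9.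

Further compounds
F1 | step 3 | mirror-image adduct (enantiomer of 6) | O=C2[C@]1(O)C=C[C@H](O2)[C@H]([Si](C)(C)c3ccccc3)[C@H]1C(C)=O
F2 | step 4 | C1-O-trimethylsilyl ether of 6 | O=C2[C@@]1(O[Si](C)(C)C)C=C[C@@H](O2)[C@@H]([Si](C)(C)c3ccccc3)[C@@H]1C(C)=O
F3 | step 4 | C1-O-trimethylsilyl ether of 7 | O=C2[C@@]1(O[Si](C)(C)C)C=C[C@@H](O2)[C@@H]([Si](C)(C)c3ccccc3)[C@@H]1OC(C)=O
F4 | step 5 | (E)-4-[benzyl(dimethyl)silyl]but-3-en-2-ol (racemic) | CC(O)/C=C/[Si](C)(C)Cc1ccccc1
F5 | step 5 | (E)-4-[benzyl(dimethyl)silyl]but-3-en-2-one | CC(=O)/C=C/[Si](C)(C)Cc1ccccc1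
F6 | step 5 | benzyl(dimethyl)silyl analogue of 6 | O=C2[C@@]1(O)C=C[C@@H](O2)[C@@H]([Si](C)(C)Cc3ccccc3)[C@@H]1C(C)=O
F7 | step 5 | benzyl(dimethyl)silyl analogue of 7 | O=C2[C@@]1(O)C=C[C@@H](O2)[C@@H]([Si](C)(C)Cc3ccccc3)[C@@H]1OC(C)=O
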